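**Retrosynthetic overview** (target from the SMILES: 4Z,6S,7S,8S,9S,10R)
1. Target 25 ← DDQ removal of the O9 PMB ether 24 ← intramolecular Heck closure of the C3–C4 bond from (Z)-alkenyl iodide 23; the ten-membered carbocycle is formed last.
2. 23 ← Z-iodo-olefination of the C5 aldehyde ← γ-lactone (O6 onto C12) ← O8 methacryloylation ← chromium-catalysed C7–C8 allylation joining furanone aldehyde 9 and allyl bromide 15.
3. 9 ← oxidative cleavage of 8 ← new Pd-catalysed enantioselective C9–C10 coupling of 2-methylfuran-3(2H)-one 4 with PMB-oxyallene 7, which sets C9 and C10.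
4. 15 ← Morita–Baylis–Hillman adduct of (S)-glyceraldehyde acetonide 12 (from (R)-but-3-ene-1,2-diol) and methyl acrylate; 4 ← acetoin and DMF dimethyl acetal; 7 ← propargyl alcohol.
5. Ring order: furanone (step 2), γ-lactone (step 13), carbocycle (step 16).

Assumption: positions use germacrane numbering (C1 furanone C=O, C2=C3, C4=C5, C6–O lactone, C7, C8–O ester, C9–OH, C10 quaternary, C11=C13, C12 lactone C=O); the ligand antipode in step 5 is chosen by analogy and is swapped if the first run gives the mirror-image product.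

**Route**

Step 1
Reactants: 1 3-hydroxybutan-2-one (acetoin, racemic); 2 N,N-dimethylformamide dimethyl acetal
Product: 3 (E)-1-(dimethylamino)-4-hydroxypent-1-en-3-one (racemic)
Conditions: neat, 90 °C, MeOH distilled off
Reagents that add atoms: none
Why: Enaminone condensation of the amide acetal with the methyl group of the ketone, driven by loss of methanol; the hydroxylated methine cannot condense.

Step 2
Reactants: 3 (E)-1-(dimethylamino)-4-hydroxypent-1-en-3-one
Product: 4 2-methylfuran-3(2H)-one (racemic)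
Conditions: AcOH/H2O (1:1), 50 °C
Reagents that add atoms: none
Why: Acid-promoted intramolecular conjugate addition of the hydroxyl to the enaminone and elimination of dimethylamine (addition–elimination) gives the 3(2H)-furanone; its C2 centre is racemic and is reset in step 5.

Step 3
Reactants: 5 prop-2-yn-1-ol
Product: 6 1-methoxy-4-[(prop-2-yn-1-yloxy)methyl]benzene
Conditions: NaH, PMBCl, Bu4NI (cat.), THF, 0 → 25 °C
Reagents that add atoms: 4-methoxybenzyl chloride, COc1ccc(CCl)cc1
Why: Williamson ether synthesis on a primary alkoxide.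

Step 4
Reactants: 6 1-methoxy-4-[(prop-2-yn-1-yloxy)methyl]benzene
Product: 7 1-methoxy-4-[(propa-1,2-dien-1-yloxy)methyl]benzene
Conditions: KOtBu (20 mol %), THF, 25 °C
Reagents that add atoms: none
Why: Base-catalysed propargyl-to-allenyl isomerisation, which stops at the oxygen-conjugated alkoxyallene.

Step 5
Reactants: 4 2-methylfuran-3(2H)-one; 7 1-methoxy-4-[(propa-1,2-dien-1-yloxy)methyl]benzene
Product: 8 (2R)-2-methyl-2-[(1S)-1-[(4-methoxyphenyl)methoxy]prop-2-en-1-yl]furan-3(2H)-one
Conditions: Pd2(dba)3·CHCl3 (2.5 mol %), (R,R)-DACH-phenyl Trost ligand (7.5 mol %), PhCO2H (10 mol %), toluene, 25 °C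
Reagents that add atoms: none
Why: Proposed new method: Pd-catalysed enantio- and diastereoselective hydroalkylation of an alkoxyallene with a 3(2H)-furanone as carbon pronucleophile, forming the C9–C10 bond; zerovalent palladium and the acid give a palladium hydride that adds to the allene to form a 1-alkoxy-π-allyl complex, the aromatic 3-furanolate derived from racemic 4 attacks the alkoxy-bearing terminus through C2 (O-attack gives a labile mixed acetal that re-ionises), and the ligand pocket selects one face of the planar furanolate (C10, R) and one face of the allyl terminus (C9, S); the closest known reaction type is the Pd/Trost-ligand addition of oxindoles, azlactones and 1,3-dicarbonyl compounds to benzyloxyallene.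

Step 6
Reactants: 8 (2R)-2-methyl-2-[(1S)-1-[(4-methoxyphenyl)methoxy]prop-2-en-1-yl]furan-3(2H)-one
Product: 9 (2R)-2-[(1R)-1-[(4-methoxyphenyl)methoxy]-2-oxoethyl]-2-methylfuran-3(2H)-one
Conditions: OsO4 (2 mol %), NaIO4 (4 equiv), 2,6-lutidine, dioxane/H2O (3:1), 25 °C
Reagents that add atoms: sodium periodate (terminal oxidant, supplies the carbonyl oxygen through OsO4), [Na+].[O-]I(=O)(=O)=O
Why: Lemieux–Johnson cleavage of the terminal vinyl group, which is far more reactive toward OsO4 than the push-pull furanone alkene; no stereocentre is touched (the descriptor at C9 changes only by priority).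

Step 7
Reactants: 10 (2R)-but-3-ene-1,2-diol
Product: 11 (4R)-2,2-dimethyl-4-vinyl-1,3-dioxolane
Conditions: Me2C(OMe)2, PPTS (cat.), CH2Cl2, 25 °C
Reagents that add atoms: 2,2-dimethoxypropane, COC(C)(C)OC
Why: Acid-catalysed transketalisation to the five-membered acetonide.

Step 8
Reactants: 11 (4R)-2,2-dimethyl-4-vinyl-1,3-dioxolane
Product: 12 (4S)-2,2-dimethyl-1,3-dioxolane-4-carbaldehyde
Conditions: O3, CH2Cl2, −78 °C; then Me2S
Reagents that add atoms: ozone, [O-][O+]=O
Why: Ozonolysis with reductive work-up; the stereocentre is untouched (descriptor changes by priority only).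

Step 9
Reactants: 12 (4S)-2,2-dimethyl-1,3-dioxolane-4-carbaldehyde; 13 methyl acrylate
Product: 14 methyl 2-[[(4S)-2,2-dimethyl-1,3-dioxolan-4-yl](hydroxy)methyl]prop-2-enoate (both carbinol epimers)
Conditions: DABCO (1 equiv), dioxane/H2O (1:1), 25 °C
Reagents that add atoms: none
Why: Morita–Baylis–Hillman reaction of an activated α-alkoxy aldehyde; the new carbinol centre is removed in step 10, so its configuration does not matter.

Step 10
Reactants: 14 methyl 2-[[(4S)-2,2-dimethyl-1,3-dioxolan-4-yl](hydroxy)methyl]prop-2-enoate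
Product: 15 methyl (2Z)-2-(bromomethyl)-3-[(4R)-2,2-dimethyl-1,3-dioxolan-4-yl]prop-2-enoate
Conditions: NBS, Me2S, CH2Cl2, 0 → 25 °C
Reagents that add atoms: N-bromosuccinimide, BrN1C(=O)CCC1=O
Why: Corey–Kim-type activation of the allylic alcohol and SN2' attack of bromide give the rearranged primary bromide with the dioxolane trans to the ester (Z).

Step 11
Reactants: 9 (2R)-2-[(1R)-1-[(4-methoxyphenyl)methoxy]-2-oxoethyl]-2-methylfuran-3(2H)-one; 15 methyl (2Z)-2-(bromomethyl)-3-[(4R)-2,2-dimethyl-1,3-dioxolan-4-yl]prop-2-enoate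
Product: 17 methyl 2-[(1R,2S,3S)-1-[(4R)-2,2-dimethyl-1,3-dioxolan-4-yl]-2-hydroxy-3-[(4-methoxyphenyl)methoxy]-3-[(2R)-2-methyl-3-oxo-2,3-dihydrofuran-2-yl]propyl]prop-2-enoate, via trimethylsilyl ether 16 (not isolated)
Conditions: CrCl2 (15 mol %), Mn powder, Me3SiCl, THF, 25 °C; then citric acid, MeOH, 0 °C
Reagents that add atoms: chlorotrimethylsilane, C[Si](C)(C)Cl (its silyl group sits only in 16 and is lost again in the work-up)
Why: Chromium-catalysed Nozaki–Hiyama–Kishi-type 2-(methoxycarbonyl)allylation in which the (Z)-allylchromium reagent reacts through its γ-carbon in a chair transition state (C7/C8 syn), on the Felkin–Anh face of the α-alkoxy aldehyde (O8/O9 anti) and on the allyl face fixed by A(1,3) strain and coordination of the dioxolane oxygen (attack anti to C5), three preferences that reinforce each other, while silylation of the alkoxide prevents lactone formation on O8.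

Step 12
Reactants: 17 homoallylic alcohol (as named in step 11); 18 2-methylprop-2-enoyl chloride
Product: 19 methyl 2-[(1S,2S,3S)-1-[(4R)-2,2-dimethyl-1,3-dioxolan-4-yl]-3-[(4-methoxyphenyl)methoxy]-2-[(2-methylprop-2-enoyl)oxy]-3-[(2R)-2-methyl-3-oxo-2,3-dihydrofuran-2-yl]propyl]prop-2-enoate
Conditions: Et3N, DMAP (cat.), CH2Cl2, 0 °C
Reagents that add atoms: none
Why: DMAP-catalysed acylation of the only free hydroxyl, which is faster than lactonisation onto the methyl ester; no stereocentre changes (the C7 descriptor changes by priority only).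

Step 13
Reactants: 19 methacrylate (as named in step 12)
Product: 21 (1S,2S)-1-[(2R,3S)-2-(hydroxymethyl)-4-methylidene-5-oxooxolan-3-yl]-2-[(4-methoxyphenyl)methoxy]-2-[(2R)-2-methyl-3-oxo-2,3-dihydrofuran-2-yl]ethyl 2-methylprop-2-enoate, via diol ester 20 (not isolated)
Conditions: AcOH/H2O (4:1), 45 °C; then CSA (cat.), CH2Cl2, 25 °C
Reagents that add atoms: none
Why: Acid hydrolysis of the acetonide frees the C6 and C5 hydroxyls, and the secondary C6–OH closes the five-membered α-methylene lactone on the acrylate ester (five- over six-membered ring; cis fusion already fixed by C6 and C7).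

Step 14
Reactants: 21 lactone alcohol (as named in step 13)
Product: 22 (1S,2S)-1-[(2R,3R)-2-formyl-4-methylidene-5-oxooxolan-3-yl]-2-[(4-methoxyphenyl)methoxy]-2-[(2R)-2-methyl-3-oxo-2,3-dihydrofuran-2-yl]ethyl 2-methylprop-2-enoate
Conditions: TEMPO (20 mol %), PhI(OAc)2, CH2Cl2, 25 °C
Reagents that add atoms: none
Why: Oxoammonium oxidation of the primary alcohol under near-neutral conditions, which avoids epimerisation at C6; the aldehyde is used crude.

Step 15
Reactants: 22 lactone aldehyde (as named in step 14)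
Product: 23 (1S,2S)-1-[(2R,3S)-2-[(1Z)-2-iodoprop-1-en-1-yl]-4-methylidene-5-oxooxolan-3-yl]-2-[(4-methoxyphenyl)methoxy]-2-[(2R)-2-methyl-3-oxo-2,3-dihydrofuran-2-yl]ethyl 2-methylprop-2-enoate
Conditions: EtPPh3I, n-BuLi, THF, then I2, −78 °C; NaN(SiMe3)2, −78 °C; then 22, −78 → −20 °C
Reagents that add atoms: ethyltriphenylphosphonium iodide, CC[P+](c1ccccc1)(c1ccccc1)c1ccccc1.[I-]; iodine, II
Why: Stork–Zhao-type Wittig olefination with the α-iodoethylidene ylide, which is Z-selective (iodine cis to C6) and fast enough at −78 °C to outrun Michael addition and α-epimerisation.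

Step 16
Reactants: 23 (Z)-alkenyl iodide (as named in step 15)
Product: 24 [(2Z,4S,8S,9S,10S,11R)-10-[(4-methoxyphenyl)methoxy]-2,11-dimethyl-7-methylidene-6,12-dioxo-5,14-dioxatricyclo[9.2.1.0(4,8)]tetradeca-1(13),2-dien-9-yl] 2-methylprop-2-enoate
Conditions: Pd(OAc)2 (20 mol %), P(2-furyl)3 (40 mol %), Ag2CO3 (1.5 equiv), toluene (1 mM, slow addition), 80 °C
Reagents that add atoms: none
Why: Intramolecular Mizoroki–Heck reaction in which the (Z)-alkenylpalladium iodide, formed with retention, adds to the furanone C2=C3 bond with the alkenyl group at C3 (β-carbon of the enone and oxygen-bearing carbon of the enol ether), and β-hydride elimination through the palladium enolate restores the furanone and closes the ten-membered ring with the 4Z geometry set by the iodide.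

Step 17
Reactants: 24 PMB ether (as named in step 16)
Product: 25 [(2Z,4S,8S,9S,10S,11R)-10-hydroxy-2,11-dimethyl-7-methylidene-6,12-dioxo-5,14-dioxatricyclo[9.2.1.0(4,8)]tetradeca-1(13),2-dien-9-yl] 2-methylprop-2-enoate (CNP0252578.5)
Conditions: DDQ, CH2Cl2/pH 7 buffer (10:1), 0 → 25 °C
Reagents that add atoms: none
Why: Oxidative cleavage of the p-methoxybenzyl ether under buffered conditions leaves the acrylate units untouched and avoids 8→9 acyl migration.

**Compound list**
1 | 3-hydroxybutan-2-one (acetoin) | CC(O)C(C)=O | starting material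
2 | N,N-dimethylformamide dimethyl acetal | COC(OC)N(C)C | starting material
3 | (E)-1-(dimethylamino)-4-hydroxypent-1-en-3-one | CC(O)C(=O)/C=C/N(C)C | intermediate
4 | 2-methylfuran-3(2H)-one | CC1OC=CC1=O | intermediate
5 | prop-2-yn-1-ol | C#CCO | starting material
6 | 1-methoxy-4-[(prop-2-yn-1-yloxy)methyl]benzene | C#CCOCc1ccc(OC)cc1 | intermediate
7 | 1-methoxy-4-[(propa-1,2-dien-1-yloxy)methyl]benzene | C=C=COCc1ccc(OC)cc1 | intermediate
8 | (2R)-2-methyl-2-[(1S)-1-[(4-methoxyphenyl)methoxy]prop-2-en-1-yl]furan-3(2H)-one | C1=CC(=O)[C@](C)(O1)[C@@H](OCc2ccc(OC)cc2)C=C | intermediate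
9 | (2R)-2-[(1R)-1-[(4-methoxyphenyl)methoxy]-2-oxoethyl]-2-methylfuran-3(2H)-one | C1=CC(=O)[C@](C)(O1)[C@@H](OCc2ccc(OC)cc2)C=O | intermediate
10 | (2R)-but-3-ene-1,2-diol | C=C[C@@H](O)CO | starting material
11 | (4R)-2,2-dimethyl-4-vinyl-1,3-dioxolane | C=C[C@@H]1COC(C)(C)O1 | intermediate
12 | (4S)-2,2-dimethyl-1,3-dioxolane-4-carbaldehyde | O=C[C@@H]1COC(C)(C)O1 | intermediate
13 | methyl acrylate | C=CC(=O)OC | starting material
14 | methyl 2-[[(4S)-2,2-dimethyl-1,3-dioxolan-4-yl](hydroxy)methyl]prop-2-enoate (carbinol epimers) | COC(=O)C(=C)C(O)[C@@H]1COC(C)(C)O1 | intermediate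
15 | methyl (2Z)-2-(bromomethyl)-3-[(4R)-2,2-dimethyl-1,3-dioxolan-4-yl]prop-2-enoate | COC(=O)/C(CBr)=C/[C@@H]1COC(C)(C)O1 | intermediate
16 | O8-trimethylsilyl ether of 17 | C1=CC(=O)[C@](C)(O1)[C@@H](OCc2ccc(OC)cc2)[C@@H](O[Si](C)(C)C)[C@H]([C@@H]3COC(C)(C)O3)C(=C)C(=O)OC | intermediate (not isolated)
17 | methyl 2-[(1R,2S,3S)-1-[(4R)-2,2-dimethyl-1,3-dioxolan-4-yl]-2-hydroxy-3-[(4-methoxyphenyl)methoxy]-3-[(2R)-2-methyl-3-oxo-2,3-dihydrofuran-2-yl]propyl]prop-2-enoate | C1=CC(=O)[C@](C)(O1)[C@@H](OCc2ccc(OC)cc2)[C@@H](O)[C@H]([C@@H]3COC(C)(C)O3)C(=C)C(=O)OC | intermediate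
18 | 2-methylprop-2-enoyl chloride | C=C(C)C(Cl)=O | starting material
19 | O8-methacrylate of 17 (1S,2S,3S) | C1=CC(=O)[C@](C)(O1)[C@@H](OCc2ccc(OC)cc2)[C@@H](OC(=O)C(C)=C)[C@H]([C@@H]3COC(C)(C)O3)C(=C)C(=O)OC | intermediate
20 | 5,6-diol methyl ester from 19 (acetonide removed) | C1=CC(=O)[C@](C)(O1)[C@@H](OCc2ccc(OC)cc2)[C@@H](OC(=O)C(C)=C)[C@H]([C@@H](O)CO)C(=C)C(=O)OC | intermediate (not isolated)
21 | (1S,2S)-1-[(2R,3S)-2-(hydroxymethyl)-4-methylidene-5-oxooxolan-3-yl]-2-[(4-methoxyphenyl)methoxy]-2-[(2R)-2-methyl-3-oxo-2,3-dihydrofuran-2-yl]ethyl 2-methylprop-2-enoate | C1=CC(=O)[C@](C)(O1)[C@@H](OCc2ccc(OC)cc2)[C@@H](OC(=O)C(C)=C)[C@H]3C(=C)C(=O)O[C@H]3CO | intermediate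
22 | (2R,3R)-2-formyl analogue of 21 | C1=CC(=O)[C@](C)(O1)[C@@H](OCc2ccc(OC)cc2)[C@@H](OC(=O)C(C)=C)[C@H]3C(=C)C(=O)O[C@H]3C=O | intermediate
23 | (2R,3S)-2-[(1Z)-2-iodoprop-1-en-1-yl] analogue of 21 | C1=CC(=O)[C@](C)(O1)[C@@H](OCc2ccc(OC)cc2)[C@@H](OC(=O)C(C)=C)[C@H]3C(=C)C(=O)O[C@H]3/C=C(/C)I | intermediate
24 | O9-(4-methoxybenzyl) ether of the target | C=C(C)C(=O)O[C@H]1[C@H]2C(=C)C(=O)O[C@H]2/C=C(/C)C2=CC(=O)[C@](C)(O2)[C@H]1OCc1ccc(OC)cc1 | intermediate
25 | CNP0252578.5 | C=C(C)C(=O)O[C@H]1[C@H]2C(=C)C(=O)O[C@H]2/C=C(/C)C2=CC(=O)[C@](C)(O2)[C@H]1O | target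

**Step count**
Total: 17 steps. Longest linear sequence: 11 steps (for example 5 → 6 → 7 → 8 → 9 → 17 → 19 → 21 → 22 → 23 → 24 → 25, steps 3–6 and 11–17; the chains from 1 and from 10 are equally long). 11/17 = 0.65.

**Three steps most likely to fail**

Step 5 (the proposed new step; risks are O- versus C-attack of the furanolate and the level and sense of diastereo- and enantiocontrol). The fallback uses known chemistry, sets out from furanone 4 with aldehyde 12 as a sacrificial chiral partner, and comes back to the route at aldehyde 9, so that steps 5 and 6 are skipped. Furanone 4 is silylated (t-BuMe2SiOTf, Et3N) to 3-(tert-butyldimethylsilyloxy)-2-methylfuran F1. A BF3·OEt2-mediated Mukaiyama aldol addition of F1 to 12 at −78 °C goes through C2 of the furan and on the Felkin–Anh face of the aldehyde to give the anti aldol (2R)-2-[(S)-[(4S)-2,2-dimethyl-1,3-dioxolan-4-yl](hydroxy)methyl]-2-methylfuran-3(2H)-one F2; its C2 epimer is removed by chromatography. Protection with 4-methoxybenzyl trichloroacetimidate and catalytic La(OTf)3 gives the PMB ether F3, aqueous acetic acid removes the acetonide to give the diol F4, and NaIO4 cleaves the diol to 9.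

Step 15 (low yields are common for α-iodo ylides with base-sensitive, epimerisable aldehydes). The fallback sets out from aldehyde 22 and comes back at macrocycle 24. Corey–Fuchs olefination (CBr4, PPh3, 2,6-lutidine) gives the 1,1-dibromoalkene F5. A Pd-catalysed Negishi coupling with MeZnCl (PdCl2(DPEphos), THF), selective for the bromide trans to the chain, gives the (Z)-2-bromopropenyl lactone F6 with bromine cis to C6. F6 is then cyclised under the conditions of step 16 to give 24.

Step 16 (medium-ring Heck closure; risks are dimerisation, reductive Heck product and attack on the methacrylate). The fallback sets out from iodide 23 and comes back at 24. Miyaura borylation (PdCl2(dppf), B2pin2, KOAc) gives the (E)-alkenyl pinacol boronate F7 with retention. A [Rh(cod)OH]2-catalysed intramolecular 1,4-addition of the alkenyl group to the furanone (dioxane/H2O, high dilution) gives the macrocyclic 2,3-dihydro derivative F8, whose C3 epimers are both usable. Dehydrogenation with IBX (DMSO, 60 °C) restores the C2=C3 bond and gives 24.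

**Further compounds**
F1 | step 5 | 3-(tert-butyldimethylsilyloxy)-2-methylfuran | Cc1occc1O[Si](C)(C)C(C)(C)C
F2 | step 5 | (2R)-2-[(S)-[(4S)-2,2-dimethyl-1,3-dioxolan-4-yl](hydroxy)methyl]-2-methylfuran-3(2H)-one | C1=CC(=O)[C@](C)(O1)[C@@H](O)[C@@H]2COC(C)(C)O2
F3 | step 5 | O-(4-methoxybenzyl) ether of F2 | C1=CC(=O)[C@](C)(O1)[C@@H](OCc2ccc(OC)cc2)[C@@H]3COC(C)(C)O3
F4 | step 5 | (2R)-2-[(1S,2S)-2,3-dihydroxy-1-[(4-methoxyphenyl)methoxy]propyl]-2-methylfuran-3(2H)-one | C1=CC(=O)[C@](C)(O1)[C@@H](OCc2ccc(OC)cc2)[C@@H](O)CO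
F5 | step 15 | 2-(2,2-dibromoethenyl) analogue of 21 | C1=CC(=O)[C@](C)(O1)[C@@H](OCc2ccc(OC)cc2)[C@@H](OC(=O)C(C)=C)[C@H]3C(=C)C(=O)O[C@H]3C=C(Br)Br
F6 | step 15 | 2-[(1Z)-2-bromoprop-1-en-1-yl] analogue of 21 | C1=CC(=O)[C@](C)(O1)[C@@H](OCc2ccc(OC)cc2)[C@@H](OC(=O)C(C)=C)[C@H]3C(=C)C(=O)O[C@H]3/C=C(/C)Br
F7 | step 16 | (E)-alkenyl pinacol boronate from 23 | C1=CC(=O)[C@](C)(O1)[C@@H](OCc2ccc(OC)cc2)[C@@H](OC(=O)C(C)=C)[C@H]3C(=C)C(=O)O[C@H]3/C=C(/C)B4OC(C)(C)C(C)(C)O4
F8 | step 16 | 2,3-dihydro derivative of 24 (C3 epimers) | C=C(C)C(=O)O[C@H]1[C@H]2C(=C)C(=O)O[C@H]2/C=C(/C)C2CC(=O)[C@](C)(O2)[C@H]1OCc1ccc(OC)cc1
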